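**Plan**
1. Retrosynthetic cuts, in order: the three O–MOM bonds; C3–C4 of ring C (formyl C4–H added across C2=C3); C4–C4a (aryllithium + DMF); C2=C3 (ester methylenation); O1–C2 (ester bond); then C4a–Br, C8a–O1 (C–H borylation/oxidation) and C6–prenyl on a resorcinol ether.
2. Feature behind the key event: C2 carries both O1 and ring B. C2–C3 can therefore be held as a 1,1-disubstituted enol ether hanging from O1, next to a C4 aldehyde on ring A. Adding C4–H across it makes C3–C4, ring C and the C2 stereocentre in one isomerisation.
3. Second feature: until C4 is attached, ring A is symmetric about the C6···C8a axis (prenyl para to O1, C5–O and C7–O alike). C4a and C8 are then equivalent, so the 6-/8-prenyl question never arises.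
4. Forward order: ring A is fully dressed first (prenyl, O1, Br) and ring B is joined as an ester. The ester C=O becomes C2=C3, Br becomes CHO, ring C closes, and the MOM groups fall last.
5. Stereochemistry: (2S) comes only from the chiral bisphosphine on rhodium in the closure of an achiral precursor. Only one base-free step follows.

Key step: step 9

Remark: atom numbers are those of the flavanone skeleton (O1, C2, C3, C4, C4a, C5–C8, C8a). Ring A is the benzo ring, ring B the 2-aryl group, ring C the pyranone.
The ligand enantiomer in step 9 is the one that gives the (2S)-product. The sense of induction must be checked on the first run.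

**Step 1**
Reactants: 1 resorcinol
Product: 2 1,3-bis(methoxymethoxy)benzene
Conditions: NaH, MOMCl, DMF, 0 °C → rt
Reagents that add atoms: chloromethyl methyl ether COCCl
Why: Williamson-type O-alkylation of the bis-phenoxide gives MOM ethers that direct the next lithiation and are removed together at the end.

**Step 2**
Reactants: 2 1,3-bis(methoxymethoxy)benzene; 3 prenyl bromide (1-bromo-3-methylbut-2-ene)
Product: 5 1,3-bis(methoxymethoxy)-2-(3-methylbut-2-enyl)benzene, via 2-lithio-1,3-bis(methoxymethoxy)benzene 4 (not isolated)
Conditions: n-BuLi, THF, 0 °C; then 3, −78 °C → rt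
Reagents that add atoms: n-butyllithium [Li]CCCC (lithium of 4 only)
Why: Directed ortho-metalation takes the doubly chelated position between the two OMOM groups, and the aryllithium displaces the primary allylic bromide (SN2).

**Step 3**
Reactants: 5 1,3-bis(methoxymethoxy)-2-(3-methylbut-2-enyl)benzene
Product: 7 3,5-bis(methoxymethoxy)-4-(3-methylbut-2-enyl)phenol, via aryl pinacol boronate 6 (not isolated)
Conditions: [Ir(OMe)(cod)]2 (cat.), 4,4'-di-tert-butyl-2,2'-bipyridine, B2pin2 (1 equiv), THF, 60 °C; then 30% H2O2, aq NaOH, 0 °C
Reagents that add atoms: bis(pinacolato)diboron CC1(C)OB(OC1(C)C)B1OC(C)(C)C(C)(C)O1 (Bpin of 6 only); hydrogen peroxide OO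
Why: Sterically governed iridium-catalysed aromatic C–H borylation reaches only the C–H without an ortho substituent (para to the prenyl group), the trisubstituted alkene is too hindered to be hydroborated, and basic peroxide oxidation turns C–B into C–O without touching the alkene.

**Step 4**
Reactants: 7 3,5-bis(methoxymethoxy)-4-(3-methylbut-2-enyl)phenol
Product: 8 2-bromo-3,5-bis(methoxymethoxy)-4-(3-methylbut-2-enyl)phenol
Conditions: NBS (1.0 equiv), CH2Cl2, −78 °C, dark
Reagents that add atoms: N-bromosuccinimide O=C1CCC(=O)N1Br
Why: In this electrophilic aromatic bromination the phloroglucinol-type ring is far more nucleophilic than the alkene, the para position is blocked and the two ortho positions are equivalent by symmetry, so one equivalent in the cold should give a single monobromide.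

**Step 5**
Reactants: 9 vanillic acid
Product: 11 3-methoxy-4-(methoxymethoxy)benzoic acid, via methoxymethyl ester 10 (not isolated)
Conditions: MOMCl, i-Pr2NEt, CH2Cl2, 0 °C → rt; then LiOH, THF/MeOH/H2O, rt; 1 M HCl to pH 4, 0 °C
Reagents that add atoms: chloromethyl methyl ether COCCl; lithium hydroxide [Li+].[OH-]
Why: Double O-alkylation is followed by saponification of the labile acyloxy acetal, while the aryl MOM ether is stable to base.

**Step 6**
Reactants: 8 2-bromo-3,5-bis(methoxymethoxy)-4-(3-methylbut-2-enyl)phenol; 11 3-methoxy-4-(methoxymethoxy)benzoic acid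
Product: 12 2-bromo-3,5-bis(methoxymethoxy)-4-(3-methylbut-2-enyl)phenyl 3-methoxy-4-(methoxymethoxy)benzoate
Conditions: DCC, DMAP (cat.), CH2Cl2, 0 °C → rt
Reagents that add atoms: none
Why: Steglich esterification forms the O1–C2 bond under neutral conditions that leave the MOM ethers, the aryl bromide and the alkene untouched.

**Step 7**
Reactants: 12 the aryl benzoate
Product: 13 2-bromo-1-{1-[3-methoxy-4-(methoxymethoxy)phenyl]vinyloxy}-3,5-bis(methoxymethoxy)-4-(3-methylbut-2-enyl)benzene
Conditions: Cp2TiMe2 (2.5 equiv), toluene, 70 °C, dark; filtration through basic alumina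
Reagents that add atoms: dimethyltitanocene C[Ti+2]C.c1cc[cH-]c1.c1cc[cH-]c1
Why: In this Petasis methylenation Cp2Ti=CH2 exchanges the ester C=O for C=CH2 by a [2+2]/retro-[2+2] sequence, a conversion with direct precedent for aryl benzoates to aryl 1-arylvinyl ethers, and no acid is present to harm the product.

**Step 8**
Reactants: 13 the bromo enol ether
Product: 15 2-{1-[3-methoxy-4-(methoxymethoxy)phenyl]vinyloxy}-4,6-bis(methoxymethoxy)-5-(3-methylbut-2-enyl)benzaldehyde, via aryllithium 14 (not isolated)
Conditions: n-BuLi (1.05 equiv), THF, −78 °C, 10 min; DMF, −78 → 0 °C; pH 7 phosphate buffer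
Reagents that add atoms: n-butyllithium [Li]CCCC (lithium of 14 only); N,N-dimethylformamide CN(C)C=O
Why: Bromine–lithium exchange at −78 °C outruns addition of n-BuLi to the styrene-type double bond and fixes the metal at C4a, DMF formylates the aryllithium (Bouveault-type formylation), and the buffered quench spares the enol ether.

**Step 9**
Reactants: 15 the enol ether aldehyde
Product: 16 (2S)-2-[3-methoxy-4-(methoxymethoxy)phenyl]-5,7-bis(methoxymethoxy)-6-(3-methylbut-2-enyl)chroman-4-one
Conditions: [Rh(cod)Cl]2 (2.5 mol %), DTBM-SEGPHOS (5.5 mol %) of the handedness that delivers the (2S)-product, NaB[3,5-(CF3)2C6H3]4 (6 mol %), 4 Å MS, THF, 60 °C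
Reagents that add atoms: none
Why: Proposed new method: the cationic monovalent rhodium bisphosphine complex inserts into the formyl C4–H bond of 15 (the C5 OMOM oxygen and the tethered alkene fill the free sites of the trivalent rhodium acyl hydride and so hold back decarbonylation), the hydride migrates to C2 of the bound C2=C3 bond while rhodium takes the CH2 terminus C3, and reductive elimination from the seven-membered acyl alkyl rhodacycle forms C3–C4. The closest known reaction type is the rhodium-catalysed endo- and enantioselective intramolecular hydroacylation of 1,1-disubstituted alkenes (ortho-allylbenzaldehydes to 3-substituted tetralones, N-(1-arylvinyl)indole-2-carbaldehydes to bicyclic ketones), and what is new here is an aryl 1-arylvinyl ether, with oxygen in the tether, as the acceptor. Ring C closes in a formal 6-endo-trig mode, acyl carbon to the unsubstituted alkene terminus. The only new stereocentre, C2, is set in the hydride transfer by the alkene face that the pocket of the twofold-symmetric ligand allows to bind, with no help from the achiral substrate. The step needs endo over exo regioselectivity, secured by the 1,1-disubstitution because the exo path runs through a tertiary alkylrhodium and a quaternary-carbon-forming elimination to a benzofuran-3-one while hydride insertion is reversible, and it needs chemoselectivity over the prenyl group, which is trisubstituted and sits meta to the formyl group where no cyclic insertion is possible. The medium is neutral and aprotic, so neither the acid-labile enol ether nor the base-labile C2–O1 bond of the product is endangered.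

**Step 10**
Reactants: 16 the tris-MOM flavanone
Product: 17 (2S)-5,7-dihydroxy-2-(4-hydroxy-3-methoxyphenyl)-6-(3-methylbut-2-enyl)chroman-4-one (target)
Conditions: HCl (1.25 M in MeOH), MeOH/THF, 40 °C, Ar
Reagents that add atoms: none
Why: Acid-catalysed transacetalisation of the three aryl MOM ethers to dimethoxymethane is the standard deprotection for prenylated flavanones, and the absence of base shuts off the retro-oxa-Michael (chalcone) path that would scramble C2 while the mild temperature limits addition of the freed phenols to the prenyl group.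

**Compound list**
1 | resorcinol | Oc1cccc(O)c1 | starting material
2 | 1,3-bis(methoxymethoxy)benzene | COCOc1cccc(OCOC)c1 | intermediate
3 | prenyl bromide | CC(C)=CCBr | starting material
4 | 2-lithio-1,3-bis(methoxymethoxy)benzene | [Li]c1c(OCOC)cccc1OCOC | intermediate
5 | 1,3-bis(methoxymethoxy)-2-(3-methylbut-2-enyl)benzene | COCOc1cccc(OCOC)c1CC=C(C)C | intermediate
6 | 2-[3,5-bis(methoxymethoxy)-4-(3-methylbut-2-enyl)phenyl]-4,4,5,5-tetramethyl-1,3,2-dioxaborolane | COCOc1cc(B2OC(C)(C)C(C)(C)O2)cc(OCOC)c1CC=C(C)C | intermediate
7 | 3,5-bis(methoxymethoxy)-4-(3-methylbut-2-enyl)phenol | COCOc1cc(O)cc(OCOC)c1CC=C(C)C | intermediate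
8 | 2-bromo-3,5-bis(methoxymethoxy)-4-(3-methylbut-2-enyl)phenol | COCOc1cc(O)c(Br)c(OCOC)c1CC=C(C)C | intermediate
9 | vanillic acid | COc1cc(C(=O)O)ccc1O | starting material
10 | methoxymethyl 3-methoxy-4-(methoxymethoxy)benzoate | COCOC(=O)c1ccc(OCOC)c(OC)c1 | intermediate
11 | 3-methoxy-4-(methoxymethoxy)benzoic acid | COCOc1ccc(C(=O)O)cc1OC | intermediate
12 | 2-bromo-3,5-bis(methoxymethoxy)-4-(3-methylbut-2-enyl)phenyl 3-methoxy-4-(methoxymethoxy)benzoate | COCOc1ccc(C(=O)Oc2cc(OCOC)c(CC=C(C)C)c(OCOC)c2Br)cc1OC | intermediate
13 | bromo aryl 1-arylvinyl ether | COCOc1ccc(C(=C)Oc2cc(OCOC)c(CC=C(C)C)c(OCOC)c2Br)cc1OC | intermediate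
14 | aryllithium from 13 | COCOc1ccc(C(=C)Oc2cc(OCOC)c(CC=C(C)C)c(OCOC)c2[Li])cc1OC | intermediate
15 | 2-{1-[3-methoxy-4-(methoxymethoxy)phenyl]vinyloxy}-4,6-bis(methoxymethoxy)-5-(3-methylbut-2-enyl)benzaldehyde | COCOc1ccc(C(=C)Oc2cc(OCOC)c(CC=C(C)C)c(OCOC)c2C=O)cc1OC | intermediate
16 | (2S)-2-[3-methoxy-4-(methoxymethoxy)phenyl]-5,7-bis(methoxymethoxy)-6-(3-methylbut-2-enyl)chroman-4-one | COCOc1ccc([C@@H]2CC(=O)c3c(cc(OCOC)c(CC=C(C)C)c3OCOC)O2)cc1OC | intermediate
17 | (2S)-5,7-dihydroxy-2-(4-hydroxy-3-methoxyphenyl)-6-(3-methylbut-2-enyl)chroman-4-one | COc1cc([C@@H]2CC(=O)c3c(cc(O)c(CC=C(C)C)c3O)O2)ccc1O | target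

Total steps: 10. Longest linear sequence: 9 (steps 1, 2, 3, 4, 6, 7, 8, 9, 10).

**Steps most likely to fail**

Step 9.
- What may go wrong: loss of CO from the acyl rhodium hydride before the hindered alkene inserts; β-aryloxide elimination from the rhodacycle, which cleaves O1–C2; acid-type aldol closure of the enol ether onto the aldehyde; or poor facial selectivity.
- Fallback, known chemistry, from 15 back to 16. The same C3–C4 bond is closed by a thiol-catalysed radical-chain hydroacylation (tert-dodecanethiol, di-tert-butyl hyponitrite, dioxane, 60 °C). The aroyl radical adds in the 6-endo mode to the CH2 terminus. The C2 radical, stabilised by O1 and ring B, takes hydrogen from the thiol and gives the racemic flavanone F1.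
- Kinetic resolution follows by asymmetric transfer hydrogenation (RuCl[(R,R)-TsDPEN](p-cymene), HCO2H/Et3N, EtOAc, rt), a reaction type established for racemic flavanones. It should reduce the (2R)-enantiomer to the cis-(2R,4R)-flavan-4-ol F2 and leave the (2S)-ketone 16, which is separated by chromatography.

Step 4.
- What may go wrong: attack of the bromonium source on the prenyl double bond, or a second bromination at the other ortho position.
- Fallback from 7 back to 8, with the polarity of the halogenation inverted. Carbamoylation of 7 (NaH, ClCONEt2, THF) gives the O-aryl diethylcarbamate F3.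
- Directed ortho-metalation (s-BuLi, TMEDA, THF, −78 °C) between the carbamate and OMOM gives the lithiated carbamate F4.
- A quench with 1,2-dibromoethane, a bromine donor that is inert to alkenes, gives the bromo carbamate F5. KOH in refluxing EtOH then frees 8.

Step 10.
- What may go wrong: acid-induced ring closure of the prenyl group onto the freed 5- or 7-hydroxyl, and erosion of the enantiomeric purity by reversible ionisation of the benzylic C2–O1 bond.
- Fallback from 16 to 17 without any Brønsted acid. The aryl acetals are exchanged for silyl ethers with TESOTf and 2,2'-bipyridyl (CH2Cl2, 0 °C), giving the tris(triethylsilyl) ether F6.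
- All three silyl groups are then removed with the weakly acidic fluoride source Et3N·3HF (THF, 0 °C → rt).

**Further compounds**
F1 | step 9 | racemic 2-[3-methoxy-4-(methoxymethoxy)phenyl]-5,7-bis(methoxymethoxy)-6-(3-methylbut-2-enyl)chroman-4-one | COCOc1ccc(C2CC(=O)c3c(cc(OCOC)c(CC=C(C)C)c3OCOC)O2)cc1OC
F2 | step 9 | (2R,4R)-2-[3-methoxy-4-(methoxymethoxy)phenyl]-5,7-bis(methoxymethoxy)-6-(3-methylbut-2-enyl)chroman-4-ol | COCOc1ccc([C@H]2C[C@@H](O)c3c(cc(OCOC)c(CC=C(C)C)c3OCOC)O2)cc1OC
F3 | step 4 | 3,5-bis(methoxymethoxy)-4-(3-methylbut-2-enyl)phenyl N,N-diethylcarbamate | CCN(CC)C(=O)Oc1cc(OCOC)c(CC=C(C)C)c(OCOC)c1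
F4 | step 4 | 2-lithio-3,5-bis(methoxymethoxy)-4-(3-methylbut-2-enyl)phenyl N,N-diethylcarbamate | CCN(CC)C(=O)Oc1cc(OCOC)c(CC=C(C)C)c(OCOC)c1[Li]
F5 | step 4 | 2-bromo-3,5-bis(methoxymethoxy)-4-(3-methylbut-2-enyl)phenyl N,N-diethylcarbamate | CCN(CC)C(=O)Oc1cc(OCOC)c(CC=C(C)C)c(OCOC)c1Br
F6 | step 10 | (2S)-2-[3-methoxy-4-(triethylsilyloxy)phenyl]-6-(3-methylbut-2-enyl)-5,7-bis(triethylsilyloxy)chroman-4-one | CC[Si](CC)(CC)Oc1ccc([C@@H]2CC(=O)c3c(cc(O[Si](CC)(CC)CC)c(CC=C(C)C)c3O[Si](CC)(CC)CC)O2)cc1OC
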